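**Plan**

- Ring A is cut at C5–C4a (electrocyclic closure) and at C8–C8a (carbanion addition to a squarate carbonyl). C5–C8 with their four oxygens go back to dimethyl squarate, and C4a=C8a goes back to the C5=C6 bond of 3-methoxy-2-phenyl-4H-pyran-4-one.
- Enabling feature: ring A has oxygen on four adjacent carbons (C5-OH, C6/C7/C8-OMe, C5 and C8 para), which is the C4O4 core of a squarate, and it is fused to ring C through an alkene (C4a=C8a) already present in a γ-pyranone. The ketene oxygen becomes 5-OH and the pre-methylated carbinol oxygen becomes 8-OMe, so no late selective methylation or demethylation is needed.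
- Ring C is traced back through its 3-hydroxy form and a 4-bromo-dihydropyranone to an Achmatowicz pyranone, and from there to furfural and phenylmagnesium bromide; ring B is bought as the phenyl group.
- Forward order: ring C first (furan, dihydropyranone, γ-pyranone), then the squarate C4 unit joined at the future C8a, then ring A last by 4π opening and 6π closure.
- Stereochemistry: the target is achiral (no stereocentre, no stereogenic alkene). The sp3 centres of intermediates are racemic or mixtures and all disappear on aromatisation.

Key step: step 8

Remark: because the target is achiral, the single-enantiomer requirement is met by the compound itself. Ring C precursors use pyranone numbering; the target uses flavone numbering (pyranone C5/C6 become C4a/C8a).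

**Route**

Step 1
Reactants: 1 furfural; 2 phenylmagnesium bromide
Product: 3 furan-2-yl(phenyl)methanol (racemic)
Conditions: PhMgBr (1.1 equiv), THF, 0 °C to rt; aq. NH4Cl
Reagents that add atoms: none
Why: Grignard 1,2-addition of an aryl magnesium halide to a non-enolisable aldehyde is fast and clean; the carbinol centre forms as a racemate, which is acceptable because this carbon becomes sp2 (C2 of the pyranone) in step 4.

Step 2
Reactants: 3 furan-2-yl(phenyl)methanol
Product: 4 6-hydroxy-2-phenyl-2H-pyran-3(6H)-one (racemic anomer mixture)
Conditions: NBS (1.05 equiv), NaHCO3 (2 equiv), THF/H2O 4:1, 0 °C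
Reagents that add atoms: water, SMILES O
Why: Achmatowicz rearrangement: oxidation of the electron-rich furan in water gives a 2,5-dioxygenated dihydrofuran that opens to the cis-enedione and is re-closed by the carbinol oxygen to the six-membered hemiacetal; the bicarbonate buffer suppresses acid-catalysed Piancatelli rearrangement of the doubly activated carbinol, and the new acetal centre (anomer mixture) is destroyed in step 4.

Step 3
Reactants: 4 6-hydroxy-2-phenyl-2H-pyran-3(6H)-one
Product: 6 4-bromo-6-hydroxy-2-phenyl-2H-pyran-3(6H)-one (racemic anomer mixture), via 4,5-dibromo adduct 5 (not isolated)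
Conditions: Br2 (1.05 equiv), CH2Cl2, −30 °C; then Et3N (1.2 equiv), −30 to 0 °C
Reagents that add atoms: bromine, SMILES BrBr
Why: Classical α-bromination of an enone by bromine addition and E1cB dehydrobromination: the amine removes the acidic C4–H next to the ketone and expels the C5 bromide, so the halogen stays on the α-carbon, as practised on the 2-alkyl analogues in γ-pyrone manufacture.

Step 4
Reactants: 6 4-bromo-6-hydroxy-2-phenyl-2H-pyran-3(6H)-one
Product: 7 3-hydroxy-2-phenyl-4H-pyran-4-one
Conditions: 2 M aq. H2SO4/1,4-dioxane 1:1, 90 °C
Reagents that add atoms: water, SMILES O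
Why: Acid-mediated isomerisation–hydrolysis of the maltol-process type: enolisation through the benzylic C2–H and ionisation of the C6 hemiacetal give a 4-bromo-3-hydroxypyrylium ion, water attacks its C4 (a vinylogous acyl bromide), and loss of HBr leaves the aromatic 3-hydroxy-4-pyranone, removing both sp3 centres.

Step 5
Reactants: 7 3-hydroxy-2-phenyl-4H-pyran-4-one
Product: 8 3-methoxy-2-phenyl-4H-pyran-4-one
Conditions: MeI (1.5 equiv), K2CO3, acetone, reflux
Reagents that add atoms: iodomethane, SMILES CI
Why: Williamson etherification of the phenol-like enolic 3-OH, the standard preparation of maltol-type methyl ethers; MeI does not alkylate the pyranone carbonyl under these conditions.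

Step 6
Reactants: 8 3-methoxy-2-phenyl-4H-pyran-4-one; 9 dimethyl squarate
Product: 11 4-hydroxy-2,3-dimethoxy-4-(5-methoxy-4-oxo-6-phenyl-4H-pyran-2-yl)cyclobut-2-en-1-one (racemic), via 6-lithiopyranone 10 (not isolated)
Conditions: LiTMP (1.1 equiv, from TMPH and n-BuLi), THF, −78 °C, 8 added dropwise, 20 min; then 9 (1.3 equiv) in THF, −78 °C; aq. NH4Cl at −78 °C
Reagents that add atoms: none
Why: Deprotonative lithiation with a hindered, non-nucleophilic amide should remove the most acidic ring proton, C6–H on the carbon bound to the ring oxygen (the counterpart of C2–H in chromones; pyranone C2 is blocked by phenyl), and the vinyl-lithium then adds 1,2 to one of the two equivalent squarate carbonyls at −78 °C, the standard entry to 4-substituted 4-hydroxycyclobutenones; the new carbinol centre is racemic and is erased in step 8.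

Step 7
Reactants: 11 4-hydroxy-2,3-dimethoxy-4-(5-methoxy-4-oxo-6-phenyl-4H-pyran-2-yl)cyclobut-2-en-1-one
Product: 12 2,3,4-trimethoxy-4-(5-methoxy-4-oxo-6-phenyl-4H-pyran-2-yl)cyclobut-2-en-1-one (racemic)
Conditions: MeI (10 equiv), Ag2O (2 equiv), K2CO3, MeCN, rt, dark
Reagents that add atoms: iodomethane, SMILES CI
Why: Silver(I) oxide-promoted O-methylation (Purdie conditions) etherifies the tertiary carbinol without forming a free alkoxide, which avoids base-induced cleavage of the hydroxycyclobutenone and is the usual way squarate adducts are capped before thermolysis; this methyl becomes the 8-OMe.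

Step 8
Reactants: 12 2,3,4-trimethoxy-4-(5-methoxy-4-oxo-6-phenyl-4H-pyran-2-yl)cyclobut-2-en-1-one
Product: 15 5-hydroxy-3,6,7,8-tetramethoxyflavone, via dienylketene 13 (not isolated), via 4aH-chromene-4,5-dione 14 (not isolated)
Conditions: degassed p-xylene (0.02 M), 138 °C, Ar
Reagents that add atoms: none
Why: Proposed new method: heating should break the cyclobutenone C1–C4 bond in a conrotatory 4π electrocyclic opening to dienylketene 13, after which the ketene carbon bonds to pyranone C5 in a thermal disrotatory 6π electrocyclisation (forming C5–C4a), and the 4a-H dienone 14, whose C4a–H lies between two carbonyl groups, enolises at once to the chelated 5-hydroxychromone. The closest known reaction type is the Moore rearrangement of squarate-derived 4-aryl-, 4-heteroaryl- and 4-alkenyl-4-alkoxycyclobutenones to mono-protected hydroquinones; what is new is the γ-pyranone as the 2π partner, which should close more readily than a benzene ring because it is only weakly aromatic and its C5 is the nucleophilic α-carbon of a vinylogous ester facing an electrophilic ketene carbon. Ring A is the only ring closed, as a six-membered all-carbon ring by 6π electrocyclisation of the ketene–diene–pyranone-alkene triene. The only stereocentre created, C4a of 14, is transient and removed by tautomerisation, so no stereocontrol is required. Two selectivities are needed: inward rotation of the pyranonyl group, secured by the outward torquoselective preference of the C4 methoxy donor, and closure at pyranone C5 only, secured because C5 is the sole carbon next to the attachment point that carries hydrogen (the other neighbour is the ring oxygen). The oxygen pattern follows from connectivity alone, the ketene oxygen ending as 5-OH and the carbinol methyl ether as 8-OMe.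

**Compound list**

1 | furfural | O=Cc1ccco1 | starting material
2 | phenylmagnesium bromide | Br[Mg]c1ccccc1 | starting material
3 | furan-2-yl(phenyl)methanol (racemic) | OC(c1ccccc1)c1ccco1 | intermediate
4 | 6-hydroxy-2-phenyl-2H-pyran-3(6H)-one (racemic, anomer mixture) | OC1C=CC(=O)C(c2ccccc2)O1 | intermediate
5 | 4,5-dibromo-6-hydroxy-2-phenyltetrahydro-2H-pyran-3-one (diastereomer mixture, not isolated) | OC1OC(c2ccccc2)C(=O)C(Br)C1Br | intermediate
6 | 4-bromo-6-hydroxy-2-phenyl-2H-pyran-3(6H)-one (racemic, anomer mixture) | OC1C=C(Br)C(=O)C(c2ccccc2)O1 | intermediate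
7 | 3-hydroxy-2-phenyl-4H-pyran-4-one | O=c1ccoc(-c2ccccc2)c1O | intermediate
8 | 3-methoxy-2-phenyl-4H-pyran-4-one | COc1c(-c2ccccc2)occc1=O | intermediate
9 | dimethyl squarate (3,4-dimethoxycyclobut-3-ene-1,2-dione) | COC1=C(OC)C(=O)C1=O | starting material
10 | 6-lithio-3-methoxy-2-phenyl-4H-pyran-4-one (not isolated) | [Li]c1cc(=O)c(OC)c(-c2ccccc2)o1 | intermediate
11 | 4-hydroxy-2,3-dimethoxy-4-(5-methoxy-4-oxo-6-phenyl-4H-pyran-2-yl)cyclobut-2-en-1-one (racemic) | COC1=C(OC)C(O)(c2cc(=O)c(OC)c(-c3ccccc3)o2)C1=O | intermediate
12 | 2,3,4-trimethoxy-4-(5-methoxy-4-oxo-6-phenyl-4H-pyran-2-yl)cyclobut-2-en-1-one (racemic) | COC1=C(OC)C(OC)(c2cc(=O)c(OC)c(-c3ccccc3)o2)C1=O | intermediate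
13 | (3Z)-2,3,4-trimethoxy-4-(5-methoxy-4-oxo-6-phenyl-4H-pyran-2-yl)buta-1,3-dien-1-one (dienylketene, not isolated) | COC(=C=O)/C(OC)=C(/OC)c1cc(=O)c(OC)c(-c2ccccc2)o1 | intermediate
14 | 3,6,7,8-tetramethoxy-2-phenyl-4aH-chromene-4,5-dione (racemic, not isolated) | COC1=C(OC)C(=O)C2C(=O)C(OC)=C(c3ccccc3)OC2=C1OC | intermediate
15 | 5-hydroxy-3,6,7,8-tetramethoxyflavone (5-hydroxy-3,6,7,8-tetramethoxy-2-phenyl-4H-chromen-4-one, achiral) | COc1c(OC)c(O)c2c(=O)c(OC)c(-c3ccccc3)oc2c1OC | target

**Step count**

Total steps: 8. Longest linear sequence: 8 steps (1 to 15; dimethyl squarate 9 enters at step 6).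

**Steps most likely to fail**

1. Step 8 (carries the "Proposed new method:" label). Closure of the dienylketene onto pyranone C5 may be too slow, so that the ketene reverts, dimerises or is captured by trace nucleophiles; or the ring may open with the pyranonyl group outward, so that no closure can follow.
Fallback, known chemistry, setting out from dimethyl squarate 9 and rejoining at the target 15: ring A is made first by the same squarate ring expansion with a simple enol ether alkene, and ring C is then built by classical flavone chemistry. 1-Methoxyvinyllithium (made beforehand from methyl vinyl ether and t-BuLi) is added to 9 at −78 °C to give 4-hydroxy-2,3-dimethoxy-4-(1-methoxyvinyl)cyclobut-2-en-1-one F1. Methylation with MeI/Ag2O gives 2,3,4-trimethoxy-4-(1-methoxyvinyl)cyclobut-2-en-1-one F2, and heating F2 in toluene should give 2,3,4,5-tetramethoxyphenol F3 by Moore rearrangement. Acylation of F3 at its only free ring position with methoxyacetic acid in BF3·OEt2 should give 1-(2-hydroxy-3,4,5,6-tetramethoxyphenyl)-2-methoxyethan-1-one F4. Allan–Robinson condensation with benzoic anhydride and sodium benzoate should give 3,5,6,7,8-pentamethoxyflavone F5, and chelation-controlled cleavage of the 5-methyl ether with BCl3 in CH2Cl2 at low temperature should give 15.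

2. Step 6. Deprotonation may occur at the wrong site (C5, directed by lithium on the carbonyl oxygen); the lithiated pyranone may attack not-yet-metalated 8; or the anion may fragment before the squarate is added.
Fallback, setting out from 8 and rejoining at 11: metalation and C–C bond formation are separated. TMPZnCl·LiCl in THF at 25 °C should zincate 8 at C6 to (5-methoxy-4-oxo-6-phenyl-4H-pyran-2-yl)zinc chloride F6, a species that does not attack the pyranone. Iodine converts it to 6-iodo-3-methoxy-2-phenyl-4H-pyran-4-one F7, on which the site of substitution can be confirmed. Iodine–magnesium exchange with i-PrMgCl·LiCl at −78 °C then gives (5-methoxy-4-oxo-6-phenyl-4H-pyran-2-yl)magnesium chloride F8 in the absence of amine and of free 8, and addition of F8 to 9 should give 11.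

3. Step 4. In hot acid the bromoenone may be lost to ring contraction or resin formation faster than it ionises and hydrolyses to the γ-pyranone.
Fallback, setting out from 4 and rejoining at 7 (it replaces steps 3 and 4): the C4 oxygen is brought in as an epoxide instead of through a halide. Hemiacetal 4 is converted with trimethyl orthoformate and catalytic BF3·OEt2 to 6-methoxy-2-phenyl-2H-pyran-3(6H)-one F9. Nucleophilic epoxidation of the enone with alkaline H2O2 should give 4,5-epoxy-6-methoxy-2-phenyltetrahydro-2H-pyran-3-one F10. Warming F10 with dilute aqueous acid should isomerise the epoxy ketone to the diosphenol and eliminate methanol to give 7, the sequence used to make maltol from the 2-methyl analogue.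

**Further compounds**

F1 | step 8 | 4-hydroxy-2,3-dimethoxy-4-(1-methoxyvinyl)cyclobut-2-en-1-one (racemic) | COC(=C)C1(O)C(OC)=C(OC)C1=O
F2 | step 8 | 2,3,4-trimethoxy-4-(1-methoxyvinyl)cyclobut-2-en-1-one (racemic) | COC(=C)C1(OC)C(OC)=C(OC)C1=O
F3 | step 8 | 2,3,4,5-tetramethoxyphenol | COc1cc(O)c(OC)c(OC)c1OC
F4 | step 8 | 1-(2-hydroxy-3,4,5,6-tetramethoxyphenyl)-2-methoxyethan-1-one | COCC(=O)c1c(O)c(OC)c(OC)c(OC)c1OC
F5 | step 8 | 3,5,6,7,8-pentamethoxyflavone | COc1c(OC)c(OC)c2c(=O)c(OC)c(-c3ccccc3)oc2c1OC
F6 | step 6 | (5-methoxy-4-oxo-6-phenyl-4H-pyran-2-yl)zinc chloride | COc1c(-c2ccccc2)oc([Zn]Cl)cc1=O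
F7 | step 6 | 6-iodo-3-methoxy-2-phenyl-4H-pyran-4-one | COc1c(-c2ccccc2)oc(I)cc1=O
F8 | step 6 | (5-methoxy-4-oxo-6-phenyl-4H-pyran-2-yl)magnesium chloride | COc1c(-c2ccccc2)oc([Mg]Cl)cc1=O
F9 | step 4 | 6-methoxy-2-phenyl-2H-pyran-3(6H)-one (racemic, anomer mixture) | COC1C=CC(=O)C(c2ccccc2)O1
F10 | step 4 | 4,5-epoxy-6-methoxy-2-phenyltetrahydro-2H-pyran-3-one (diastereomer mixture) | COC1OC(c2ccccc2)C(=O)C2OC12
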